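Ring B is built last by a [3+3] union of a ring A ketone carrying the C5(=O)–C10–C9 unit with a C6–C7–C8 allenylphosphonate. In one flask the allylic alkoxide adds to the allene, the phosphonate-stabilised anion undergoes a carbanion-accelerated Claisen rearrangement (C8–C9), and the resulting keto phosphonate anion olefinates the C5 ketone (C5=C6). The step exploits the 1,3-placement of C5 and C9 about quaternary C10 and of C6 and C8 about oxygenated C7 in ring B; the tethering oxygen ends as the C7 oxygen. C10, set by palladium catalysis, relays C9; C8, C7, C6 and C5 then follow by substrate control.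

Key step: step 6

Remark: positions are given in labdane numbering (C1 to C20) and α is the face opposite the C10 methyl group; the C8 configuration of 13 is not relayed, because step 7 passes through the C7–C8 enolate.

Step 1
Reactants: 1 2,2,6-trimethylcyclohexan-1-one (racemic); 2 allyl chloroformate
Product: 3 allyl 2,6,6-trimethylcyclohex-1-en-1-yl carbonate
Conditions: LiN(SiMe3)2, THF, −78 °C; then 2, −78 → 20 °C
Reagents that add atoms: allyl chloroformate, C=CCOC(Cl)=O
Why: the ketone has one enolisable position, so a single tetrasubstituted lithium enolate forms and the hard chloroformate acylates it on oxygen (enol carbonate formation).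

Step 2
Reactants: 3 allyl 2,6,6-trimethylcyclohex-1-en-1-yl carbonate
Product: 4 (R)-2-allyl-2,6,6-trimethylcyclohexan-1-one
Conditions: Pd2(dba)3 (2.5 mol %), (R)-t-BuPHOX (6 mol %), THF, 25 °C
Reagents that add atoms: none
Why: decarboxylative asymmetric allylic alkylation (Tsuji type), in which zerovalent palladium ionises the carbonate, CO2 is lost and the enolate and allyl partners recombine inside the chiral phosphinooxazoline pocket to set the C10 quaternary centre; the (R) ligand is chosen because the (S) ligand is expected to give the (S) ketone.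

Step 3
Reactants: 4 (R)-2-allyl-2,6,6-trimethylcyclohexan-1-one
Product: 5 (E)-3-[(1R)-1,3,3-trimethyl-2-oxocyclohexyl]prop-2-en-1-yl acetate
Conditions: Pd(OAc)2 (10 mol %), 1,4-benzoquinone (2 equiv), DMSO/AcOH (1:1), 40 °C
Reagents that add atoms: acetic acid, CC(=O)O
Why: sulfoxide-promoted allylic C–H acetoxylation, in which divalent palladium cleaves a C9–H bond to a π-allyl complex and acetate attacks the unhindered terminus C12, giving the linear (E) acetate with the double bond moved to C9=C11.

Step 4
Reactants: 5 (E)-3-[(1R)-1,3,3-trimethyl-2-oxocyclohexyl]prop-2-en-1-yl acetate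
Product: 6 (R)-2-[(E)-3-hydroxyprop-1-en-1-yl]-2,6,6-trimethylcyclohexan-1-one
Conditions: K2CO3, MeOH, 20 °C
Reagents that add atoms: none
Why: methanolysis (transesterification) of the primary acetate; the ketone has no α-hydrogen, so C10 cannot epimerise.

Step 5
Reactants: 7 but-3-yn-2-ol (racemic); 8 diethyl chlorophosphite
Product: 10 diethyl buta-1,2-dien-1-ylphosphonate (racemic), via propargyl phosphite 9 (not isolated)
Conditions: Et3N, CH2Cl2, −78 → 20 °C
Reagents that add atoms: diethyl chlorophosphite, CCOP(Cl)OCC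
Why: O-phosphitylation followed by the spontaneous [2,3]-sigmatropic rearrangement of the propargyl phosphite to the allenylphosphonate; the allene chirality is erased in step 6.

Step 6
Reactants: 6 (R)-2-[(E)-3-hydroxyprop-1-en-1-yl]-2,6,6-trimethylcyclohexan-1-one; 10 diethyl buta-1,2-dien-1-ylphosphonate
Product: 13 8β-methyl-9β-vinyl bicyclic enone (13,14,15,16-tetranorlabda-5,11-dien-7-one; 8α-H 9α-H), via allyl vinyl ether anion 11 (not isolated), via keto phosphonate anion 12 (not isolated)
Conditions: KH (1.3 equiv), THF, 0 °C; 10, −20 → 0 °C; then LiCl, DMSO, 20 °C; then 70 °C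
Reagents that add atoms: diethyl buta-1,2-dien-1-ylphosphonate, CCOP(=O)(OCC)C=C=CC
Why: The potassium alkoxide of 6 adds to the central allene carbon of 10 and gives directly the phosphonate-stabilised allyl anion 11, which undergoes a carbanion-accelerated Claisen rearrangement through a chair transition state (C8–C9 forms and the former C12 oxygen becomes the C7 carbonyl) to the keto phosphonate anion 12; on warming, C6 of 12 adds to the C5 ketone and the oxaphosphetane collapses (intramolecular Horner–Wadsworth–Emmons olefination), forming C5–C6 as the C5=C6 bond with loss of diethyl phosphate. The closest known reaction types are the carbanion-accelerated Claisen rearrangement of 2-(phosphonomethyl) allyl vinyl ethers made from allenylphosphonates and the Michael/intramolecular Horner–Wadsworth–Emmons cyclohexenone annulation; each stage is known for its substrate class and only running them in one flask is the accepted risk. Ring B closes in the olefination by a 6-(enolendo)-exo-trig attack of C6 on C5, whereas the sigmatropic stage closes no ring. C9 is controlled by relay from C10: the alkene should react on the face anti to the C10–C5 acyl bond with the small C10 methyl gauche to the incoming C8 substituent, which places the vinyl group β (9α-H); C8 should emerge 8β-methyl from the chair with both alkene units (E), but it is enolisable and is reset in step 7. The step needs regioselection of the [3,3] shift through C8 and not C6, secured because only that path leaves a phosphonate-stabilised carbanion, and chemoselection for the C5 ketone, secured because it is non-enolisable and within reach of C6 only intramolecularly.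

Step 7
Reactants: 13 8β-methyl-9β-vinyl bicyclic enone
Product: 14 8α-hydroxy-8β-methyl-9β-vinyl enone (8α-hydroxy-13,14,15,16-tetranorlabda-5,11-dien-7-one)
Conditions: KN(SiMe3)2, THF, −78 °C; then 3-phenyl-2-(phenylsulfonyl)oxaziridine, −78 °C; NH4Cl
Reagents that add atoms: 3-phenyl-2-(phenylsulfonyl)oxaziridine, O=S(=O)(c1ccccc1)N1OC1c1ccccc1
Why: Davis hydroxylation of the potassium enolate, where C8–H is the only acidic position (both γ-carbons are quaternary) and the oxidant approaches the C7–C8 enolate from the α face, anti to the 10β-methyl and 9β-vinyl groups, so either C8 epimer of 13 gives 8α-OH/8β-CH3.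

Step 8
Reactants: 14 8α-hydroxy-8β-methyl-9β-vinyl enone
Product: 15 13,14,15,16-tetranorlabda-5,11-diene-7β,8α-diol
Conditions: NaBH4, CeCl3·7H2O, MeOH, −40 °C
Reagents that add atoms: none
Why: Luche 1,2-reduction, in which hydride adds to C7 axially from the α face, anti to the axial 8β-methyl group, to give the equatorial 7β-alcohol trans to the 8α-hydroxyl.

Step 9
Reactants: 15 13,14,15,16-tetranorlabda-5,11-diene-7β,8α-diol
Product: 16 7β,8α-bis(triethylsilyloxy)-13,14,15,16-tetranorlabda-5,11-diene
Conditions: Et3SiOTf (3 equiv), 2,6-lutidine, CH2Cl2, −78 → 0 °C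
Reagents that add atoms: triethylsilyl trifluoromethanesulfonate, CC[Si](CC)(CC)OS(=O)(=O)C(F)(F)F
Why: the silyl triflate silylates both the secondary allylic and the tertiary alcohol, which leaves O6 as the only oxygen that can later be acetylated and prevents O8 from forming a lactol at the aldehyde stage.

Step 10
Reactants: 16 7β,8α-bis(triethylsilyloxy)-13,14,15,16-tetranorlabda-5,11-diene
Product: 17 7β,8α-bis(triethylsilyloxy)-13,14,15,16-tetranorlabdane-6α,12-diol (5α-H)
Conditions: 9-BBN, THF, 20 °C; then BH3·THF, 0 → 40 °C; then NaOH, H2O2, 0 °C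
Reagents that add atoms: hydrogen peroxide, OO
Why: hydroboration–oxidation, in which 9-BBN takes the vinyl group (anti-Markovnikov, no B–H left for intramolecular delivery) and borane then adds syn across C5=C6 from the α face with boron on the less substituted C6 (anti to the 10β-methyl and to the allylic 7β-silyloxy group), so oxidation with retention sets 5α-H and 6α-OH.

Step 11
Reactants: 17 7β,8α-bis(triethylsilyloxy)-13,14,15,16-tetranorlabdane-6α,12-diol
Product: 18 6α-hydroxy-7β,8α-bis(triethylsilyloxy)-13,14,15,16-tetranorlabdan-12-al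
Conditions: TEMPO (10 mol %), PhI(OAc)2, CH2Cl2, 20 °C
Reagents that add atoms: none
Why: oxoammonium (TEMPO) oxidation is selective for the primary alcohol over the hindered secondary 6α-hydroxyl.

Step 12
Reactants: 18 6α-hydroxy-7β,8α-bis(triethylsilyloxy)-13,14,15,16-tetranorlabdan-12-al
Product: 19 (12Z)-13-iodo-7β,8α-bis(triethylsilyloxy)-14,15-dinorlabd-12-en-6α-ol
Conditions: EtPPh3I, n-BuLi, THF, 20 °C; I2, −78 °C; NaN(SiMe3)2, −20 °C; then 18, −78 °C (excess ylide)
Reagents that add atoms: ethyltriphenylphosphonium iodide, CC[P+](c1ccccc1)(c1ccccc1)c1ccccc1.[I-]; iodine, [I][I]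
Why: Wittig olefination with the α-iodoethylidene ylide (Stork–Zhao type), which is kinetically Z-selective (iodine cis to C11) and tolerates the free hindered 6-hydroxyl when the ylide is in excess.

Step 13
Reactants: 19 (12Z)-13-iodo-7β,8α-bis(triethylsilyloxy)-14,15-dinorlabd-12-en-6α-ol
Product: 20 (12Z)-6α-acetoxy-13-iodo-7β,8α-bis(triethylsilyloxy)-14,15-dinorlabd-12-ene
Conditions: Ac2O, DMAP, pyridine, 40 °C
Reagents that add atoms: acetic anhydride, CC(=O)OC(C)=O
Why: DMAP-catalysed acylation of the only free hydroxyl group.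

Step 14
Reactants: 20 (12Z)-6α-acetoxy-13-iodo-7β,8α-bis(triethylsilyloxy)-14,15-dinorlabd-12-ene
Product: 21 6α-acetoxy-7β,8α-bis(triethylsilyloxy)labda-12Z,14-diene
Conditions: tributyl(vinyl)stannane, Pd(PPh3)4 (5 mol %), CuI (10 mol %), DMF, 40 °C
Reagents that add atoms: tributyl(vinyl)stannane, C=C[Sn](CCCC)(CCCC)CCCC
Why: Stille coupling (oxidative addition of zerovalent palladium to the alkenyl iodide, transmetalation, reductive elimination) proceeds with retention of alkene geometry and gives the (12Z)-diene.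

Step 15
Reactants: 21 6α-acetoxy-7β,8α-bis(triethylsilyloxy)labda-12Z,14-diene
Product: 22 CNP0138393.1, (5S,6R,7S,8S,9R,10S)-6-acetoxylabda-12Z,14-diene-7,8-diol
Conditions: HF·pyridine, pyridine, THF, 0 → 20 °C
Reagents that add atoms: none
Why: fluoride cleavage of both triethylsilyl ethers under buffered, weakly acidic conditions, which avoids the base-induced acetyl shift from O6 to O7.

Compound list
1 | 2,2,6-trimethylcyclohexan-1-one (racemic) | CC1CCCC(C)(C)C1=O | starting material
2 | allyl chloroformate | C=CCOC(Cl)=O | starting material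
3 | allyl 2,6,6-trimethylcyclohex-1-en-1-yl carbonate | C=CCOC(=O)OC1=C(C)CCCC1(C)C | intermediate
4 | (R)-2-allyl-2,6,6-trimethylcyclohexan-1-one | C=CC[C@@]1(C)CCCC(C)(C)C1=O | intermediate
5 | (E)-3-[(1R)-1,3,3-trimethyl-2-oxocyclohexyl]prop-2-en-1-yl acetate | CC(=O)OC/C=C/[C@@]1(C)CCCC(C)(C)C1=O | intermediate
6 | (R)-2-[(E)-3-hydroxyprop-1-en-1-yl]-2,6,6-trimethylcyclohexan-1-one | OC/C=C/[C@@]1(C)CCCC(C)(C)C1=O | intermediate
7 | but-3-yn-2-ol (racemic) | CC(O)C#C | starting material
8 | diethyl chlorophosphite | CCOP(Cl)OCC | starting material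
9 | but-3-yn-2-yl diethyl phosphite (not isolated) | CCOP(OCC)OC(C)C#C | intermediate
10 | diethyl buta-1,2-dien-1-ylphosphonate (racemic) | CCOP(=O)(OCC)C=C=CC | intermediate
11 | potassium salt of the allyl anion of diethyl [(2E)-2-({(2E)-3-[(1R)-1,3,3-trimethyl-2-oxocyclohexyl]prop-2-en-1-yl}oxy)but-2-en-1-yl]phosphonate (not isolated) | CCOP(=O)(OCC)[CH-]/C(OC/C=C/[C@@]1(C)CCCC(C)(C)C1=O)=C\C.[K+] | intermediate
12 | potassium salt of diethyl {3-methyl-2-oxo-4-[(1R)-1,3,3-trimethyl-2-oxocyclohexyl]hex-5-en-1-yl}phosphonate, 8β-methyl and 9α-H (not isolated) | C=C[C@H]([C@@]1(C)CCCC(C)(C)C1=O)[C@@H](C)C(=O)[CH-]P(=O)(OCC)OCC.[K+] | intermediate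
13 | 13,14,15,16-tetranorlabda-5,11-dien-7-one with 8β-methyl (8α-H), 9β-vinyl (9α-H), 10β-methyl | C=C[C@H]1[C@@H](C)C(=O)C=C2C(C)(C)CCC[C@@]21C | intermediate
14 | 8α-hydroxy-13,14,15,16-tetranorlabda-5,11-dien-7-one (8β-methyl, 9β-vinyl) | C=C[C@H]1[C@](C)(O)C(=O)C=C2C(C)(C)CCC[C@@]21C | intermediate
15 | 13,14,15,16-tetranorlabda-5,11-diene-7β,8α-diol | C=C[C@H]1[C@](C)(O)[C@@H](O)C=C2C(C)(C)CCC[C@@]21C | intermediate
16 | 7β,8α-bis(triethylsilyloxy)-13,14,15,16-tetranorlabda-5,11-diene | C=C[C@H]1[C@](C)(O[Si](CC)(CC)CC)[C@@H](O[Si](CC)(CC)CC)C=C2C(C)(C)CCC[C@@]21C | intermediate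
17 | 7β,8α-bis(triethylsilyloxy)-13,14,15,16-tetranorlabdane-6α,12-diol (5α-H) | OCC[C@H]1[C@](C)(O[Si](CC)(CC)CC)[C@@H](O[Si](CC)(CC)CC)[C@H](O)[C@H]2C(C)(C)CCC[C@@]21C | intermediate
18 | 6α-hydroxy-7β,8α-bis(triethylsilyloxy)-13,14,15,16-tetranorlabdan-12-al | O=CC[C@H]1[C@](C)(O[Si](CC)(CC)CC)[C@@H](O[Si](CC)(CC)CC)[C@H](O)[C@H]2C(C)(C)CCC[C@@]21C | intermediate
19 | (12Z)-13-iodo-7β,8α-bis(triethylsilyloxy)-14,15-dinorlabd-12-en-6α-ol | C/C(I)=C/C[C@H]1[C@](C)(O[Si](CC)(CC)CC)[C@@H](O[Si](CC)(CC)CC)[C@H](O)[C@H]2C(C)(C)CCC[C@@]21C | intermediate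
20 | (12Z)-6α-acetoxy-13-iodo-7β,8α-bis(triethylsilyloxy)-14,15-dinorlabd-12-ene | C/C(I)=C/C[C@H]1[C@](C)(O[Si](CC)(CC)CC)[C@@H](O[Si](CC)(CC)CC)[C@H](OC(C)=O)[C@H]2C(C)(C)CCC[C@@]21C | intermediate
21 | 6α-acetoxy-7β,8α-bis(triethylsilyloxy)labda-12Z,14-diene | C=C/C(C)=C\C[C@H]1[C@](C)(O[Si](CC)(CC)CC)[C@@H](O[Si](CC)(CC)CC)[C@H](OC(C)=O)[C@H]2C(C)(C)CCC[C@@]21C | intermediate
22 | CNP0138393.1, (5S,6R,7S,8S,9R,10S)-6-acetoxylabda-12Z,14-diene-7,8-diol (6α-OAc, 7β-OH, 8α-OH) | C=C/C(C)=C\C[C@H]1[C@](C)(O)[C@@H](O)[C@H](OC(C)=O)[C@H]2C(C)(C)CCC[C@@]21C | target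

Total step count: 15. Longest linear sequence: 14 steps (steps 1 to 4 and 6 to 15; step 5 is a one-step side branch).

Steps most likely to fail

Step 6. The sigmatropic shift may show poor facial selectivity at C9, or the ring-closing olefination may stall at the doubly neopentyl C5 ketone. The fallback makes the same two bonds by an ester-dianion Claisen and an aldol condensation and sets out from 6. Acylation with 2,2,5,6-tetramethyl-4H-1,3-dioxin-4-one (xylene, 130 °C) gives (E)-3-[(1R)-1,3,3-trimethyl-2-oxocyclohexyl]prop-2-en-1-yl 2-methyl-3-oxobutanoate F1. Its dianion (LiN(iPr)2, 2.2 equiv, THF, −78 → 65 °C) undergoes the Carroll rearrangement to 2-acetyl-2-methyl-3-[(1R)-1,3,3-trimethyl-2-oxocyclohexyl]pent-4-enoic acid F2, which loses CO2 on warming to give (R)-2,2,6-trimethyl-6-(4-methyl-5-oxohex-1-en-3-yl)cyclohexan-1-one F3, where C9 epimers could be separated. KOH in xylene at 110 °C then closes ring B by aldol condensation and the route is rejoined at 13; rearrangement, decarboxylation and condensation can be run in one flask.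

Step 3. C–H cleavage next to the quaternary carbon may be sluggish, and Wacker-type oxidation or branched acetate formation may compete. The fallback brings in the oxygen by ene chemistry and sets out from 4. RuHCl(CO)(PPh3)3 (toluene, 110 °C) moves the double bond one position, the only one open to it, and gives (R,E)-2,2,6-trimethyl-6-(prop-1-en-1-yl)cyclohexan-1-one F4. SeO2 (cat.) with t-BuOOH in CH2Cl2 then oxidises the only allylic C–H position (ene reaction, then [2,3]-shift) and the route is rejoined at 6.

Step 10. Borane may add slowly to the hindered C5=C6 bond, face selectivity may erode, or silyl ethers may be lost in the oxidative work-up. The fallback sets C5–H and C6–O by epoxide chemistry and sets out from 16. 9-BBN alone, then NaOH/H2O2, gives 7β,8α-bis(triethylsilyloxy)-13,14,15,16-tetranorlabd-5-en-12-ol F5. mCPBA with NaHCO3 epoxidises the trisubstituted alkene from the α face to 5α,6α-epoxy-7β,8α-bis(triethylsilyloxy)-13,14,15,16-tetranorlabdan-12-ol F6. Cp2TiCl (trivalent titanium, from Cp2TiCl2 and Mn) with 1,4-cyclohexadiene in THF opens the epoxide homolytically at C5, the tertiary radical takes hydrogen from the α face, and the route is rejoined at 17.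

Further compounds
F1 | step 6 | (E)-3-[(1R)-1,3,3-trimethyl-2-oxocyclohexyl]prop-2-en-1-yl 2-methyl-3-oxobutanoate | CC(=O)C(C)C(=O)OC/C=C/[C@@]1(C)CCCC(C)(C)C1=O
F2 | step 6 | 2-acetyl-2-methyl-3-[(1R)-1,3,3-trimethyl-2-oxocyclohexyl]pent-4-enoic acid (C8 epimers) | CC(=O)C(C)(C(=O)O)[C@H](C=C)[C@@]1(C)CCCC(C)(C)C1=O
F3 | step 6 | (R)-2,2,6-trimethyl-6-(4-methyl-5-oxohex-1-en-3-yl)cyclohexan-1-one (C8 epimers) | CC(=O)C(C)[C@H](C=C)[C@@]1(C)CCCC(C)(C)C1=O
F4 | step 3 | (R,E)-2,2,6-trimethyl-6-(prop-1-en-1-yl)cyclohexan-1-one | C/C=C/[C@@]1(C)CCCC(C)(C)C1=O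
F5 | step 10 | 7β,8α-bis(triethylsilyloxy)-13,14,15,16-tetranorlabd-5-en-12-ol | OCC[C@H]1[C@](C)(O[Si](CC)(CC)CC)[C@@H](O[Si](CC)(CC)CC)C=C2C(C)(C)CCC[C@@]21C
F6 | step 10 | 5α,6α-epoxy-7β,8α-bis(triethylsilyloxy)-13,14,15,16-tetranorlabdan-12-ol | OCC[C@H]1[C@](C)(O[Si](CC)(CC)CC)[C@@H](O[Si](CC)(CC)CC)[C@@H]3O[C@@]32C(C)(C)CCC[C@@]21C
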